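C7 is the ring ArCH–O carbon, C8 bears C9H2–O–acyl, C8' bears C7'H(OH)Ar, C9' is the ring OCH2, O7' is the carbinol oxygen, and ring A is the tetrahydrofuran O9'–C7–C8–C8'–C9'.
Enabling feature: the C9 arm on C8 and the C7' carbinol arm on C8' lie on the same face of ring A. With C9 at the aldehyde level, O7' can close on it to a second five-membered ring B (O7'–C7'–C8'–C8–C9), so the target is the hydride-opened form of a cis-fused 2,6-diaryl-3,7-dioxabicyclo[3.3.0]octane acetal.
Cuts: first the coumarate C(=O)–O9 bond. Then, with C9 re-closed onto O7' as a methyl acetal, the C7–O9' and C7–C8 bonds together (aryl aldehyde acetal plus 2,3-dihydrofuran-3-ylmethanol). Last the C7'–C8' aldol bond and the terminal alkene that hides C9.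
Forward: ring B arises first (lactol on alkene cleavage, then cyclic enol ether) and ring A is annulated onto it in one operation. Ring B is then hydrolysed and reduced open at C9, the freed primary alcohol is esterified, and the three phenols are unmasked.
Stereochemistry: C7' and C8' come from an Evans syn aldol on (S)-4-benzyloxazolidin-2-one, C8 from the enforced cis fusion, and C7 from exo placement of the aryl group on the bicycle. The E double bond comes ready-made in commercial p-coumaric acid.
Key step: step 9

Remark: Ar = 3-methoxy-4-(triisopropylsilyloxy)phenyl. The acetal/lactol carbon C9 forms as anomer mixtures (methyl acetals drawn as one anomer, lactols without a descriptor at C9), and this centre is erased in steps 8 and 11.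

Step 1
Reactants: 1 vanillin
Product: 2 3-methoxy-4-(triisopropylsilyloxy)benzaldehyde
Conditions: TIPSCl, imidazole, DMF, rt
Reagents that add atoms: triisopropylsilyl chloride, CC(C)[Si](Cl)(C(C)C)C(C)C
Why: Imidazole-promoted O-silylation of a phenol; the aryl TIPS ether should outlast the boron aldol with its peroxide work-up, hydride, silyl triflate and aqueous acetic acid, and still leave with fluoride at the end.

Step 2
Reactants: 2 3-methoxy-4-(triisopropylsilyloxy)benzaldehyde
Product: 3 dimethyl acetal of 2 [4-(dimethoxymethyl)-2-methoxy-1-(triisopropylsilyloxy)benzene]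
Conditions: HC(OMe)3, MeOH, PPTS (cat.), rt; Et3N, concentrate, short basic alumina plug
Reagents that add atoms: trimethyl orthoformate, COC(OC)OC; methanol, CO
Why: Acid-catalysed acetalisation of an aromatic aldehyde with the orthoester as water scavenger; PPTS is too weak to touch the silyl ether, and residual aldehyde and methanol are removed because both would consume the silyl triflate in step 9.

Step 3
Reactants: 4 (S)-4-benzyloxazolidin-2-one; 5 pent-4-enoyl chloride
Product: 7 (S)-4-benzyl-3-(pent-4-enoyl)oxazolidin-2-one, via lithium oxazolidinide 6 (not isolated)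
Conditions: n-BuLi, THF, −78 °C; then 5, −78 → 0 °C
Reagents that add atoms: none
Why: N-acylation of a lithiated oxazolidinone by an acid chloride, the standard entry to Evans imides, which leaves the auxiliary stereocentre untouched.

Step 4
Reactants: 7 (S)-4-benzyl-3-(pent-4-enoyl)oxazolidin-2-one; 2 3-methoxy-4-(triisopropylsilyloxy)benzaldehyde
Product: 10 syn aldol adduct (4S)-4-benzyl-3-{(2S)-2-[(S)-hydroxy(Ar)methyl]pent-4-enoyl}oxazolidin-2-one, via Z-boron enolate 8 (not isolated), via boron aldolate 9 (not isolated)
Conditions: Bu2BOTf, i-Pr2NEt, CH2Cl2, 0 °C; 2, −78 → 0 °C; pH 7 buffer/MeOH/30% H2O2, 0 °C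
Reagents that add atoms: none
Why: Evans syn aldol: soft enolisation gives only the Z boron enolate 8, which adds to 2 through a chair-like Zimmerman–Traxler transition state on the enolate face turned away from the benzyl group, so C8' and C7' are set together as the (2S,3S) syn pair.

Step 5
Reactants: 10 syn aldol adduct
Product: 13 lactol (4S)-4-benzyl-3-{[(2S,3S)-2-Ar-5-hydroxytetrahydrofuran-3-yl]carbonyl}oxazolidin-2-one (Ar trans to acyl; anomer mixture), via vicinal diol 11 (not isolated), via hydroxy aldehyde 12 (not isolated)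
Conditions: OsO4 (cat.), NaIO4, 2,6-lutidine, dioxane/H2O, rt
Reagents that add atoms: OsO4, O=[Os](=O)(=O)=O; NaIO4 (terminal oxygen source), [Na+].[O-]I(=O)(=O)=O
Why: Lemieux–Johnson oxidation (catalytic dihydroxylation, then periodate glycol cleavage, with lutidine holding the pH) removes the terminal CH2, and the γ-hydroxy aldehyde 12 closes at once through O7' to the five-membered lactol, in which the syn aldol pair appears as a trans 2-aryl-3-acyl relationship on ring B.

Step 6
Reactants: 13 lactol
Product: 14 methyl acetal (4S)-4-benzyl-3-{[(2S,3S)-2-Ar-5-methoxytetrahydrofuran-3-yl]carbonyl}oxazolidin-2-one (anomer mixture; 5R drawn)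
Conditions: MeOH, PPTS (cat.), rt
Reagents that add atoms: methanol, CO
Why: Acid-catalysed lactol-to-methyl-acetal exchange (Fischer glycosidation type) masks C9 against the hydride of the next step, under catalysis mild enough not to ionise the benzylic C7'–O7' bond.

Step 7
Reactants: 14 methyl acetal imide
Product: 15 [(2S,3R)-2-Ar-5-methoxytetrahydrofuran-3-yl]methanol (Ar trans to CH2OH; anomer mixture; 5R drawn)
Conditions: LiBH4, THF, 0 °C → rt
Reagents that add atoms: none
Why: Reductive removal of the Evans auxiliary with LiBH4, which attacks the exocyclic imide carbonyl, turns C9' into the primary carbinol without epimerising C8' and returns 4 for reuse.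

Step 8
Reactants: 15 [(2S,3R)-2-Ar-5-methoxytetrahydrofuran-3-yl]methanol
Product: 17 (2S,3R)-2-Ar-3-(trimethylsilyloxymethyl)-2,3-dihydrofuran, via TMS ether 16 (not isolated)
Conditions: Me3SiOTf (2.5 equiv), i-Pr2NEt (4 equiv), CH2Cl2, −20 °C → rt; aq NaHCO3; Et3N-washed silica plug, used at once
Reagents that add atoms: trimethylsilyl triflate, C[Si](C)(C)OS(=O)(=O)C(F)(F)F
Why: Silyl triflate with a hindered amine does two known jobs in one flask, O-silylation of the alcohol and acetal-to-enol-ether elimination (the triflate ionises the methyl acetal and the amine takes a proton from C8, the only β-position), which erases the anomeric centre and leaves C7' and C8' untouched.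

Step 9
Reactants: 17 (2S,3R)-2-Ar-3-(trimethylsilyloxymethyl)-2,3-dihydrofuran; 3 dimethyl acetal of 2
Product: 19 (1R,2S,5S,6S)-2,6-di-Ar-4-methoxy-3,7-dioxabicyclo[3.3.0]octane (cis-fused; both aryl groups exo; methoxy drawn exo), via mixed acetal 18 (not isolated)
Conditions: Me3SiOTf (0.2 equiv), 2,6-di-tert-butyl-4-methylpyridine (0.3 equiv), 4 Å MS, CH2Cl2, −78 °C → 0 °C, held until the C7 epimers no longer change; Et3N
Reagents that add atoms: none
Why: Me3SiOTf moves the silyl ether oxygen O9' of 17 onto acetal 3 with loss of MeOSiMe3 (mixed acetal 18), ionises 18 to the E aryl oxocarbenium ion ArC7H=O9'(+)–C9'H2 that hangs from C8', the nucleophilic β-carbon C8 of the cyclic enol ether adds to C7, and MeOSiMe3 caps the new C9 oxocarbenium ion from the convex face and so returns the catalyst. The closest known reaction type is the intramolecular Mukaiyama aldol/Prins-type addition of an enol ether to an acetal, already established for 2-aryl-2,3-dihydrofuran-3-ylmethanols and aryl aldehyde dimethyl acetals, so that only the trans substrate and the silyl ether variant are new. One ring is closed, tetrahydrofuran ring A (O9'–C7–C8–C8'–C9'), in a five-membered mode that is exo to the C8=C9 bond and endo to the C7=O9' bond. C8 is controlled by the one-carbon tether on C8', which can bring C7 only to the face of ring B that carries C9' and thus forces the cis fusion, while the configuration at C9 is of no consequence. C7 needs its aryl group exo: the extended transition state with O9' folded toward the convex side keeps the aryl group of the E ion pseudo-equatorial and clear of ring B, and since a compact transition state with the aryl group stacked over C9–O7' would give the endo epimer, the mixture is warmed so that the plain benzylic ether bond C7–O9' can re-ionise and reclose toward the less crowded exo,exo isomer, whereas activation of the acetal oxygen O7' only opens and recloses C9–O7' and leaves C7' alone. The chemoselectivity needed, O-exchange before C–C bond formation and no addition of oxygen across C8=C9, is secured by the substrate, in which O7' is locked in the enol ether so that only O9' can carry the carbenium carbon, and by the proton-free silyl-transfer medium.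

Step 10
Reactants: 19 bicyclic methyl acetal
Product: 20 bicyclic lactol (1R,2S,5S,6S)-2,6-di-Ar-3,7-dioxabicyclo[3.3.0]octan-4-ol (anomer mixture)
Conditions: AcOH/THF/H2O, 35 °C
Reagents that add atoms: water, O
Why: Mild acid hydrolysis of a 2-alkoxytetrahydrofuran acetal, which ionises at C9 (assisted by O7') far more easily than either benzylic ether does at this acidity, so C7 and C7' should keep their configuration and the aryl silyl ethers stay on.

Step 11
Reactants: 20 bicyclic lactol
Product: 22 diol [(2S,3R,4R)-2-Ar-4-[(S)-hydroxy(Ar)methyl]tetrahydrofuran-3-yl]methanol (free 7'-OH; free primary 9-OH), via hydroxy aldehyde 21 (not isolated)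
Conditions: NaBH4, MeOH/THF, 0 °C
Reagents that add atoms: none
Why: Borohydride reduction of a lactol through its ring-opened tautomer 21 converts C9 into the primary alcohol and frees O7'H in the same event without breaking any bond to a stereocentre; a hydride donor is used instead of a silane and Lewis acid, which would only deoxygenate C9 and keep ring B closed.

Step 12
Reactants: 23 (E)-p-coumaric acid
Product: 25 (E)-4-(triisopropylsilyloxy)cinnamic acid, via bis-TIPS derivative 24 (not isolated)
Conditions: TIPSCl (2.2 equiv), imidazole, DMF, rt; then AcOH/THF/H2O, rt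
Reagents that add atoms: triisopropylsilyl chloride, CC(C)[Si](Cl)(C(C)C)C(C)C
Why: Exhaustive silylation followed by selective solvolysis; a silyl ester is hydrolysed by dilute aqueous acid much faster than an aryl TIPS ether, and the E alkene is not touched.

Step 13
Reactants: 22 diol; 25 (E)-4-(triisopropylsilyloxy)cinnamic acid
Product: 27 tris-TIPS ester [(2S,3R,4R)-2-Ar-4-[(S)-hydroxy(Ar)methyl]tetrahydrofuran-3-yl]methyl (E)-4-(triisopropylsilyloxy)cinnamate, via O-acylisourea 26 (not isolated)
Conditions: EDC·HCl, DMAP (cat.), 25 (1.0 equiv), CH2Cl2, 0 °C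
Reagents that add atoms: none
Why: Steglich-type carbodiimide esterification in which the unhindered primary 9-OH should outrun the secondary benzylic 7'-OH flanked by ring A, helped by low temperature and by keeping the acid as the limiting component.

Step 14
Reactants: 27 tris-TIPS ester
Product: 28 target [(2S,3R,4R)-2-(4-hydroxy-3-methoxyphenyl)-4-[(S)-hydroxy(4-hydroxy-3-methoxyphenyl)methyl]tetrahydrofuran-3-yl]methyl (E)-3-(4-hydroxyphenyl)prop-2-enoate
Conditions: TBAF/AcOH (1:1, 3.5 equiv), THF, 0 °C; pH 7 buffer work-up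
Reagents that add atoms: none
Why: Fluoride cleavage of aryl silyl ethers, the most fluoride-labile class of silyl ether, buffered with acetic acid so that phenols and not phenoxides are released, which should spare the cinnamate ester and prevent quinone methide formation at C7 and C7'.

Compound list
1 | vanillin | COc1cc(C=O)ccc1O | starting material
2 | 3-methoxy-4-(triisopropylsilyloxy)benzaldehyde | COc1cc(C=O)ccc1O[Si](C(C)C)(C(C)C)C(C)C | intermediate
3 | dimethyl acetal of 2 | COc1cc(C(OC)OC)ccc1O[Si](C(C)C)(C(C)C)C(C)C | intermediate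
4 | (S)-4-benzyloxazolidin-2-one | O=C1N[C@@H](Cc2ccccc2)CO1 | starting material
5 | pent-4-enoyl chloride | C=CCCC(Cl)=O | starting material
6 | lithium salt of 4 (not isolated) | [Li+].O=C1[N-][C@@H](Cc2ccccc2)CO1 | intermediate
7 | (S)-4-benzyl-3-(pent-4-enoyl)oxazolidin-2-one | C=CCCC(=O)N1[C@@H](Cc2ccccc2)COC1=O | intermediate
8 | Z-dibutylboron enolate of 7 (not isolated) | C=CC/C=C(\OB(CCCC)CCCC)N1[C@@H](Cc2ccccc2)COC1=O | intermediate
9 | dibutylboron aldolate of 10 (not isolated) | COc1cc([C@@H](OB(CCCC)CCCC)[C@H](CC=C)C(=O)N2[C@@H](Cc3ccccc3)COC2=O)ccc1O[Si](C(C)C)(C(C)C)C(C)C | intermediate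
10 | (2S,3S) syn aldol adduct | COc1cc([C@@H](O)[C@H](CC=C)C(=O)N2[C@@H](Cc3ccccc3)COC2=O)ccc1O[Si](C(C)C)(C(C)C)C(C)C | intermediate
11 | vicinal diol from dihydroxylation of 10 (epimers at the new carbinol, not isolated) | COc1cc([C@@H](O)[C@H](CC(O)CO)C(=O)N2[C@@H](Cc3ccccc3)COC2=O)ccc1O[Si](C(C)C)(C(C)C)C(C)C | intermediate
12 | γ-hydroxy aldehyde (not isolated) | COc1cc([C@@H](O)[C@H](CC=O)C(=O)N2[C@@H](Cc3ccccc3)COC2=O)ccc1O[Si](C(C)C)(C(C)C)C(C)C | intermediate
13 | trans-2-aryl-3-acyl lactol (anomers) | COc1cc([C@H]2OC(O)C[C@@H]2C(=O)N3[C@@H](Cc4ccccc4)COC3=O)ccc1O[Si](C(C)C)(C(C)C)C(C)C | intermediate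
14 | methyl acetal of 13 (one anomer drawn) | COc1cc([C@H]2O[C@@H](OC)C[C@@H]2C(=O)N3[C@@H](Cc4ccccc4)COC3=O)ccc1O[Si](C(C)C)(C(C)C)C(C)C | intermediate
15 | [(2S,3R)-2-Ar-5-methoxytetrahydrofuran-3-yl]methanol (one anomer drawn) | COc1cc([C@H]2O[C@@H](OC)C[C@@H]2CO)ccc1O[Si](C(C)C)(C(C)C)C(C)C | intermediate
16 | TMS ether of 15 (not isolated) | COc1cc([C@H]2O[C@@H](OC)C[C@@H]2CO[Si](C)(C)C)ccc1O[Si](C(C)C)(C(C)C)C(C)C | intermediate
17 | (2S,3R)-2-Ar-3-(trimethylsilyloxymethyl)-2,3-dihydrofuran | COc1cc([C@H]2OC=C[C@@H]2CO[Si](C)(C)C)ccc1O[Si](C(C)C)(C(C)C)C(C)C | intermediate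
18 | mixed methyl dihydrofuranylmethyl acetal of 2 (epimers at the acetal carbon, not isolated) | COc1cc([C@H]2OC=C[C@@H]2COC(OC)c3ccc(O[Si](C(C)C)(C(C)C)C(C)C)c(OC)c3)ccc1O[Si](C(C)C)(C(C)C)C(C)C | intermediate
19 | exo,exo-2,6-di-Ar-4-methoxy-3,7-dioxabicyclo[3.3.0]octane (1R,2S,4R,5S,6S as drawn) | COc1cc([C@H]2O[C@@H](OC)[C@@H]3[C@@H](c4ccc(O[Si](C(C)C)(C(C)C)C(C)C)c(OC)c4)OC[C@H]23)ccc1O[Si](C(C)C)(C(C)C)C(C)C | intermediate
20 | bicyclic lactol (anomers) | COc1cc([C@H]2OC(O)[C@@H]3[C@@H](c4ccc(O[Si](C(C)C)(C(C)C)C(C)C)c(OC)c4)OC[C@H]23)ccc1O[Si](C(C)C)(C(C)C)C(C)C | intermediate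
21 | ring-opened hydroxy aldehyde tautomer of 20 (not isolated) | COc1cc([C@@H](O)[C@H]2CO[C@H](c3ccc(O[Si](C(C)C)(C(C)C)C(C)C)c(OC)c3)[C@H]2C=O)ccc1O[Si](C(C)C)(C(C)C)C(C)C | intermediate
22 | bis-TIPS diol (7S,8R,7'S,8'R) | COc1cc([C@@H](O)[C@H]2CO[C@H](c3ccc(O[Si](C(C)C)(C(C)C)C(C)C)c(OC)c3)[C@H]2CO)ccc1O[Si](C(C)C)(C(C)C)C(C)C | intermediate
23 | (E)-p-coumaric acid | O=C(O)/C=C/c1ccc(O)cc1 | starting material
24 | triisopropylsilyl (E)-4-(triisopropylsilyloxy)cinnamate (not isolated) | CC(C)[Si](C(C)C)(C(C)C)OC(=O)/C=C/c1ccc(O[Si](C(C)C)(C(C)C)C(C)C)cc1 | intermediate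
25 | (E)-4-(triisopropylsilyloxy)cinnamic acid | O=C(O)/C=C/c1ccc(O[Si](C(C)C)(C(C)C)C(C)C)cc1 | intermediate
26 | O-acylisourea from 25 and EDC (not isolated) | CCN=C(NCCCN(C)C)OC(=O)/C=C/c1ccc(O[Si](C(C)C)(C(C)C)C(C)C)cc1 | intermediate
27 | tris-TIPS ester | COc1cc([C@@H](O)[C@H]2CO[C@H](c3ccc(O[Si](C(C)C)(C(C)C)C(C)C)c(OC)c3)[C@H]2COC(=O)/C=C/c2ccc(O[Si](C(C)C)(C(C)C)C(C)C)cc2)ccc1O[Si](C(C)C)(C(C)C)C(C)C | intermediate
28 | CNP0330050.2 | COc1cc([C@@H](O)[C@H]2CO[C@H](c3ccc(O)c(OC)c3)[C@H]2COC(=O)/C=C/c2ccc(O)cc2)ccc1O | target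

Total step count: 14.
Longest linear sequence: 11 steps (steps 3, 4, 5, 6, 7, 8, 9, 10, 11, 13, 14 from 4 and 5; the same length from vanillin through steps 1, 4 to 11, 13, 14).

Steps most likely to fail

Step 9: poor facial control at C7.
- The closure may run through the compact arrangement in which the aryl group lies over ring B, which puts it on the concave face.
- The energy gap between exo and endo aryl groups on this bicycle is small, so warming may level the epimers instead of correcting them.
- Premature intermolecular attack of the enol ether on the acetal-derived cation, before O9' has exchanged, would also deliver C7 to the wrong face of C8.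

The fallback uses known reaction types only, with C7–C8 made by a lactone aldol and C7–O9' by a stereoconvergent benzylic cycloetherification. It sets out from 10 and rejoins at 20. The carbinol of 10 is silylated (TBSOTf, 2,6-lutidine) to the TBS ether F1, and LiBH4 removes the auxiliary to give the pentenol F2. Lemieux–Johnson cleavage now lets O9' close on the new aldehyde to the lactol F3, and Dess–Martin periodinane oxidises this to the β-substituted butyrolactone F4. The lithium enolate of F4 (LiN(SiMe3)2, THF, −78 °C) should add to aldehyde 2 on the face away from the C8' side chain. This gives the trans aldol lactone F5 with the C8 configuration of the target and an irrelevant mixture at the C7 carbinol. Camphorsulfonic acid in wet CH2Cl2 then removes the TBS group, and O7' takes over the lactone carbonyl (translactonisation to ring B). The released O9'H closes on the C7 benzylic cation formed from either carbinol epimer, with the aryl group turning away from ring B, to give the exo,exo bicyclic lactone F6. Finally i-Bu2AlH (CH2Cl2, −78 °C) reduces F6 to lactol 20.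

Step 8: loss of material through misdirected ionisation and through the lability of the product.
- The silyl triflate may open the benzylic C7'–O7' bond instead of the acetal.
- Elimination may stall at the silylated acetal.
- The enol ether and its TMS ether may hydrolyse on isolation.

In the fallback the double bond is introduced earlier by a different elimination, from 13 to 17. Lactol 13 is treated with MsCl and Et3N (sulfonylation of the anomeric hydroxyl and loss of methanesulfonate, the usual lactol-to-dihydrofuran dehydration) to give the dihydrofuran imide F7. LiBH4 removes the auxiliary to give the dihydrofuranylmethanol F8, and Me3SiCl/Et3N silylates it under acid-free conditions to 17.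

Step 14: damage during the threefold desilylation. Any phenoxide that escapes the buffer can expel the benzylic oxygen at C7' or C7 (quinone methide formation, epimerisation or loss of water), cleave the cinnamate, or shift it from O9 to O7'.

In the fallback the order of ester formation and unmasking is reversed, from 22 to 28. Diol 22 is desilylated first (TBAF/AcOH, THF, 0 °C), when no ester is present, to the free tetraol F9. Unprotected p-coumaric acid 23 is then joined to the primary 9-OH by a Mitsunobu esterification (PPh3, DIAD, THF, 0 °C). This redox condensation is known to esterify phenolic acids chemoselectively beside free phenols, and it activates the primary alcohol ahead of the hindered secondary one. It gives 28 directly and makes steps 12 and 13 unnecessary.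

Further compounds
F1 | step 9 | (4S)-4-benzyl-3-{(2S)-2-[(S)-(tert-butyldimethylsilyloxy)(Ar)methyl]pent-4-enoyl}oxazolidin-2-one | COc1cc([C@@H](O[Si](C)(C)C(C)(C)C)[C@H](CC=C)C(=O)N2[C@@H](Cc3ccccc3)COC2=O)ccc1O[Si](C(C)C)(C(C)C)C(C)C
F2 | step 9 | (2R)-2-[(S)-(tert-butyldimethylsilyloxy)(Ar)methyl]pent-4-en-1-ol | COc1cc([C@@H](O[Si](C)(C)C(C)(C)C)[C@H](CC=C)CO)ccc1O[Si](C(C)C)(C(C)C)C(C)C
F3 | step 9 | (4R)-4-[(S)-(tert-butyldimethylsilyloxy)(Ar)methyl]tetrahydrofuran-2-ol (anomers) | COc1cc([C@@H](O[Si](C)(C)C(C)(C)C)[C@H]2COC(O)C2)ccc1O[Si](C(C)C)(C(C)C)C(C)C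
F4 | step 9 | (4R)-4-[(S)-(tert-butyldimethylsilyloxy)(Ar)methyl]dihydrofuran-2(3H)-one | COc1cc([C@@H](O[Si](C)(C)C(C)(C)C)[C@H]2COC(=O)C2)ccc1O[Si](C(C)C)(C(C)C)C(C)C
F5 | step 9 | (3S,4R)-trans-3-[hydroxy(Ar)methyl]-4-[(S)-(tert-butyldimethylsilyloxy)(Ar)methyl]dihydrofuran-2(3H)-one (carbinol epimers) | COc1cc([C@@H](O[Si](C)(C)C(C)(C)C)[C@H]2COC(=O)[C@@H]2C(O)c3ccc(O[Si](C(C)C)(C(C)C)C(C)C)c(OC)c3)ccc1O[Si](C(C)C)(C(C)C)C(C)C
F6 | step 9 | (1R,2S,5S,6S)-exo,exo-2,6-di-Ar-3,7-dioxabicyclo[3.3.0]octan-4-one | COc1cc([C@H]2OC(=O)[C@@H]3[C@@H](c4ccc(O[Si](C(C)C)(C(C)C)C(C)C)c(OC)c4)OC[C@H]23)ccc1O[Si](C(C)C)(C(C)C)C(C)C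
F7 | step 8 | (4S)-4-benzyl-3-{[(2S,3S)-2-Ar-2,3-dihydrofuran-3-yl]carbonyl}oxazolidin-2-one | COc1cc([C@H]2OC=C[C@@H]2C(=O)N3[C@@H](Cc4ccccc4)COC3=O)ccc1O[Si](C(C)C)(C(C)C)C(C)C
F8 | step 8 | [(2S,3R)-2-Ar-2,3-dihydrofuran-3-yl]methanol | COc1cc([C@H]2OC=C[C@@H]2CO)ccc1O[Si](C(C)C)(C(C)C)C(C)C
F9 | step 14 | [(2S,3R,4R)-2-(4-hydroxy-3-methoxyphenyl)-4-[(S)-hydroxy(4-hydroxy-3-methoxyphenyl)methyl]tetrahydrofuran-3-yl]methanol | COc1cc([C@@H](O)[C@H]2CO[C@H](c3ccc(O)c(OC)c3)[C@H]2CO)ccc1O
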